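**Retrosynthetic overview**

1. The target is the linear pentamer A–CH2–B–CH2–C–CH2–B'–CH2–A' and has no stereocentre. A and A' are 2-butanoyl-4,4-dimethylcyclohexadienone rings; B, B' and C are hexasubstituted butanoylphloroglucinol benzene rings. The strategy rests on the two methylene carbons attached to central ring C: each joins ring C to an aryl carbon of ring B (or B') that lies between two oxygen-bearing carbons, a diarylmethane C(sp3)–C(sp2) bond.
2. Key disconnection: both of these CH2–aryl bonds are cut at once, giving the bis(bromomethyl) trimethyl ether of ring C (12) and two copies of the ring A–ring B arylboronate (21). They are joined by a two-directional Suzuki–Miyaura coupling, and the thirteen methyl ethers are cleaved last.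
3. Boronate 21 comes from aryl bromide 19 (Miyaura borylation), 19 from dimer 16 (enol O-methylation), and 16 from C-benzylation of the butyrylfilicinic acid dianion (4) with the bromo(bromomethyl) ring B unit 15. This sets the outer CH2–ring A bond by leaving group, not by phenol reactivity.
4. No ring is constructed. All five six-membered rings come from phlorobutyrophenone 1; rings A/A' are obtained first by dearomatising gem-dimethylation (step 1), and rings B/B' and C are carried as trimethyl ethers.

Key step: step 9

Remark on the chemistry: the ring A bis(methyl enol ether) is drawn as the cross-conjugated 2,5-dienone, with both methoxy groups next to the CMe2 carbon. A positional isomer of these vinylogous esters would behave alike in steps 8 and 9 and gives the same triketone ring in step 10.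

**Route**

Step 1
Reactants: 1 phlorobutyrophenone [1-(2,4,6-trihydroxyphenyl)butan-1-one]; 2 iodomethane
Product: 4 butyrylfilicinic acid (2-butanoyl-3,5-dihydroxy-4,4-dimethylcyclohexa-2,5-dien-1-one), via 3-methylphlorobutyrophenone 3 (not isolated)
Conditions: NaOMe (3 equiv), MeI (2.2 equiv), MeOH, 0 °C to rt; then 1 M HCl
Reagents that add atoms: iodomethane CI
Why: Dearomatising C-methylation of an acylphloroglucinol polyanion in methanol, in which the second methyl group should enter at the already methylated and most electron-rich ring carbon to give the gem-dimethyl acylfilicinic acid pattern, with over-methylated and 3,5-dimethyl by-products removed by crystallisation or chromatography.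

Step 2
Reactants: 1 phlorobutyrophenone; 5 dimethyl sulfate
Product: 8 1-(2,4,6-trimethoxyphenyl)butan-1-one, via 4-O-methyl ether 6 (not isolated), via 2-hydroxy-4,6-dimethoxy ketone 7 (not isolated)
Conditions: Me2SO4 (4 equiv), K2CO3, acetone, reflux
Reagents that add atoms: dimethyl sulfate COS(=O)(=O)OC
Why: Williamson-type O-methylation with a hard electrophile, which should alkylate the phenoxide on oxygen and not on ring carbon, the chelated ortho-hydroxyl being the last to react under reflux with excess reagent.

Step 3
Reactants: 8 1-(2,4,6-trimethoxyphenyl)butan-1-one; 9 formaldehyde (as paraformaldehyde); 10 hydrogen bromide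
Product: 12 1-[3,5-bis(bromomethyl)-2,4,6-trimethoxyphenyl]butan-1-one, via mono(bromomethyl) ketone 11 (not isolated)
Conditions: (CH2O)n (excess), 33% HBr in AcOH, 50 °C
Reagents that add atoms: formaldehyde C=O; hydrogen bromide Br
Why: Blanc-type bromomethylation (electrophilic aromatic substitution by protonated formaldehyde, then conversion of the benzylic alcohol into the bromide), directed to the two free ring positions that are each ortho or para to all three methoxy groups, the hexasubstituted product being unable to react further.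

Step 4
Reactants: 8 1-(2,4,6-trimethoxyphenyl)butan-1-one; 13 N-bromosuccinimide
Product: 14 1-(3-bromo-2,4,6-trimethoxyphenyl)butan-1-one
Conditions: NBS (1.0 equiv), MeCN, 0 °C to rt
Reagents that add atoms: N-bromosuccinimide O=C1CCC(=O)N1Br
Why: Electrophilic aromatic bromination of an activated trimethoxyarene in a polar solvent, held at the mono-bromide by stoichiometry and by the deactivating and twisting effect of the first bromine.

Step 5
Reactants: 14 1-(3-bromo-2,4,6-trimethoxyphenyl)butan-1-one; 9 formaldehyde (as paraformaldehyde); 10 hydrogen bromide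
Product: 15 1-[3-bromo-5-(bromomethyl)-2,4,6-trimethoxyphenyl]butan-1-one
Conditions: (CH2O)n, 33% HBr in AcOH, 60 °C
Reagents that add atoms: formaldehyde C=O; hydrogen bromide Br
Why: Blanc-type bromomethylation at the only remaining ring position, which is still flanked by two methoxy groups and para to the third, so that a single benzylic bromide should result.

Step 6
Reactants: 4 butyrylfilicinic acid (1.2 equiv); 15 1-[3-bromo-5-(bromomethyl)-2,4,6-trimethoxyphenyl]butan-1-one
Product: 16 2-butanoyl-6-[(3-bromo-5-butanoyl-2,4,6-trimethoxyphenyl)methyl]-3,5-dihydroxy-4,4-dimethylcyclohexa-2,5-dien-1-one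
Conditions: NaOMe (2.0 equiv per 4), MeOH/THF, 0 °C to rt; then 1 M HCl
Reagents that add atoms: none
Why: C-alkylation of a cyclic β-dicarbonyl dianion by a benzylic bromide (SN2), in which the last-formed enolate carbon C6, the only ring CH of 4, is the most nucleophilic site and the protic solvent favours carbon over oxygen, as in the C-methylation of step 1.

Step 7
Reactants: 16 ring A–ring B dimer bromide; 17 (trimethylsilyl)diazomethane
Product: 19 2-butanoyl-6-[(3-bromo-5-butanoyl-2,4,6-trimethoxyphenyl)methyl]-3,5-dimethoxy-4,4-dimethylcyclohexa-2,5-dien-1-one, via ring A mono enol ether 18 (not isolated)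
Conditions: TMSCHN2 (2 M in hexanes, 4 equiv), toluene/MeOH 4:1, 0 °C to rt
Reagents that add atoms: (trimethylsilyl)diazomethane C[Si](C)(C)C=[N+]=[N-]
Why: Diazomethane-type O-methylation of acidic enols (proton transfer from the vinylogous acid, then methyl transfer to oxygen), which needs no base, cannot alkylate on carbon and should leave the aryl bromide, aryl ethers and ketones untouched.

Step 8
Reactants: 19 ring A–ring B dimer bromide with ring A as bis(methyl enol ether); 20 bis(pinacolato)diboron
Product: 21 2-butanoyl-6-{[3-butanoyl-2,4,6-trimethoxy-5-(4,4,5,5-tetramethyl-1,3,2-dioxaborolan-2-yl)phenyl]methyl}-3,5-dimethoxy-4,4-dimethylcyclohexa-2,5-dien-1-one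
Conditions: B2pin2 (1.5 equiv), Pd2(dba)3 (2.5 mol%), XPhos (10 mol%), KOAc (3 equiv), 1,4-dioxane, 100 °C
Reagents that add atoms: bis(pinacolato)diboron CC1(C)OB(OC1(C)C)B1OC(C)(C)C(C)(C)O1
Why: Miyaura borylation, in which oxidative addition of zerovalent palladium to the di-ortho-substituted aryl bromide and acetate-assisted transmetalation with the diboron are made possible by the bulky biaryl phosphine, while the weak base leaves ketones and vinylogous esters alone.

Step 9
Reactants: 12 1-[3,5-bis(bromomethyl)-2,4,6-trimethoxyphenyl]butan-1-one (1 equiv); 21 ring A–ring B arylboronate (2.5 equiv)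
Product: 23 per-O-methylated pentamer (tridecamethyl ether of the target), via mono-coupled benzylic bromide 22 (not isolated)
Conditions: Pd(OAc)2 (10 mol%), SPhos (20 mol%), K3PO4 (6 equiv), toluene/H2O 10:1, degassed, 80 °C
Reagents that add atoms: none
Why: Zerovalent palladium formed from Pd(OAc)2 and SPhos inserts into a benzylic C–Br bond of 12, phosphate-assisted transmetalation transfers the ring B aryl group from boronate 21, and reductive elimination forms the CH2–C(aryl) bond; the cycle then repeats on the mono-coupled bromide 22 at the second arm. This is a Suzuki–Miyaura cross-coupling of a benzylic bromide with an arylboronic ester, a known way to diarylmethanes. No ring is closed and no stereocentre is formed; the step makes the two skeletal bonds between the methylene carbons on ring C and rings B and B'. The selectivity needed is cross-coupling at both arms ahead of protodeboronation of the di-ortho-methoxy arylboronate, benzylic homocoupling and hydrolysis of the bromide; the fast oxidative addition of the benzylic bromide, the bulky electron-rich SPhos ligand, the excess of 21, the small amount of water and the pinacol ester form of boron all work in that direction. Because electrophile and nucleophile are fixed by bromine and boron and no free phenol or enol is present, no retro-Michael (quinone methide) exchange of methylene bridges can scramble the order A–B–C–B'–A'. The aryl ketones and the vinylogous ester groups of ring A should not react with phosphate at 80 °C.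

Step 10
Reactants: 23 per-O-methylated pentamer
Product: 25 target CNP0188003.0, via tridecakis(dibromoboryl) ether 24 (not isolated)
Conditions: BBr3 (1 M in CH2Cl2, ca. 30 equiv), CH2Cl2, −78 °C to rt; then ice/H2O
Reagents that add atoms: none
Why: Lewis acid-mediated ether cleavage (boron coordination to oxygen, then bromide attack at methyl), which should remove the nine hindered aryl methyl ethers and the four vinylogous methyl esters alike, the boron-bound oxygens being hydrolysed to the phenols and enols on aqueous work-up.

**Compound list**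

1 | phlorobutyrophenone, 1-(2,4,6-trihydroxyphenyl)butan-1-one | CCCC(=O)c1c(O)cc(O)cc1O | starting material
2 | iodomethane | CI | starting material
3 | 3-methylphlorobutyrophenone, 1-(2,4,6-trihydroxy-3-methylphenyl)butan-1-one | CCCC(=O)c1c(O)cc(O)c(C)c1O | intermediate
4 | butyrylfilicinic acid, 2-butanoyl-3,5-dihydroxy-4,4-dimethylcyclohexa-2,5-dien-1-one | CCCC(=O)C1=C(O)C(C)(C)C(O)=CC1=O | intermediate
5 | dimethyl sulfate | COS(=O)(=O)OC | starting material
6 | 1-(2,6-dihydroxy-4-methoxyphenyl)butan-1-one | CCCC(=O)c1c(O)cc(OC)cc1O | intermediate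
7 | 1-(2-hydroxy-4,6-dimethoxyphenyl)butan-1-one | CCCC(=O)c1c(O)cc(OC)cc1OC | intermediate
8 | 1-(2,4,6-trimethoxyphenyl)butan-1-one | CCCC(=O)c1c(OC)cc(OC)cc1OC | intermediate
9 | formaldehyde (used as paraformaldehyde) | C=O | starting material
10 | hydrogen bromide | Br | starting material
11 | 1-[3-(bromomethyl)-2,4,6-trimethoxyphenyl]butan-1-one | CCCC(=O)c1c(OC)cc(OC)c(CBr)c1OC | intermediate
12 | 1-[3,5-bis(bromomethyl)-2,4,6-trimethoxyphenyl]butan-1-one (ring C unit) | CCCC(=O)c1c(OC)c(CBr)c(OC)c(CBr)c1OC | intermediate
13 | N-bromosuccinimide | O=C1CCC(=O)N1Br | starting material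
14 | 1-(3-bromo-2,4,6-trimethoxyphenyl)butan-1-one | CCCC(=O)c1c(OC)cc(OC)c(Br)c1OC | intermediate
15 | 1-[3-bromo-5-(bromomethyl)-2,4,6-trimethoxyphenyl]butan-1-one (ring B unit) | CCCC(=O)c1c(OC)c(Br)c(OC)c(CBr)c1OC | intermediate
16 | 2-butanoyl-6-[(3-bromo-5-butanoyl-2,4,6-trimethoxyphenyl)methyl]-3,5-dihydroxy-4,4-dimethylcyclohexa-2,5-dien-1-one | CCCC(=O)C1=C(O)C(C)(C)C(O)=C(Cc2c(OC)c(Br)c(OC)c(C(=O)CCC)c2OC)C1=O | intermediate
17 | (trimethylsilyl)diazomethane | C[Si](C)(C)C=[N+]=[N-] | starting material
18 | 2-butanoyl-6-[(3-bromo-5-butanoyl-2,4,6-trimethoxyphenyl)methyl]-3-hydroxy-5-methoxy-4,4-dimethylcyclohexa-2,5-dien-1-one | CCCC(=O)C1=C(O)C(C)(C)C(OC)=C(Cc2c(OC)c(Br)c(OC)c(C(=O)CCC)c2OC)C1=O | intermediate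
19 | 2-butanoyl-6-[(3-bromo-5-butanoyl-2,4,6-trimethoxyphenyl)methyl]-3,5-dimethoxy-4,4-dimethylcyclohexa-2,5-dien-1-one | CCCC(=O)C1=C(OC)C(C)(C)C(OC)=C(Cc2c(OC)c(Br)c(OC)c(C(=O)CCC)c2OC)C1=O | intermediate
20 | bis(pinacolato)diboron | CC1(C)OB(OC1(C)C)B1OC(C)(C)C(C)(C)O1 | starting material
21 | 2-butanoyl-6-{[3-butanoyl-2,4,6-trimethoxy-5-(4,4,5,5-tetramethyl-1,3,2-dioxaborolan-2-yl)phenyl]methyl}-3,5-dimethoxy-4,4-dimethylcyclohexa-2,5-dien-1-one | CCCC(=O)C1=C(OC)C(C)(C)C(OC)=C(Cc2c(OC)c(B3OC(C)(C)C(C)(C)O3)c(OC)c(C(=O)CCC)c2OC)C1=O | intermediate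
22 | mono-coupled benzylic bromide: ring C carrying one ring A–ring B arm and one remaining bromomethyl group | CCCC(=O)C1=C(OC)C(C)(C)C(OC)=C(Cc2c(OC)c(Cc3c(OC)c(CBr)c(OC)c(C(=O)CCC)c3OC)c(OC)c(C(=O)CCC)c2OC)C1=O | intermediate
23 | per-O-methylated pentamer (tridecamethyl ether of the target) | CCCC(=O)C1=C(OC)C(C)(C)C(OC)=C(Cc2c(OC)c(Cc3c(OC)c(Cc4c(OC)c(CC5=C(OC)C(C)(C)C(OC)=C(C(=O)CCC)C5=O)c(OC)c(C(=O)CCC)c4OC)c(OC)c(C(=O)CCC)c3OC)c(OC)c(C(=O)CCC)c2OC)C1=O | intermediate
24 | tridecakis(dibromoboryl) ether of the target (boron-bound form before hydrolysis) | CCCC(=O)C1=C(OB(Br)Br)C(C)(C)C(OB(Br)Br)=C(Cc2c(OB(Br)Br)c(Cc3c(OB(Br)Br)c(Cc4c(OB(Br)Br)c(CC5=C(OB(Br)Br)C(C)(C)C(OB(Br)Br)=C(C(=O)CCC)C5=O)c(OB(Br)Br)c(C(=O)CCC)c4OB(Br)Br)c(OB(Br)Br)c(C(=O)CCC)c3OB(Br)Br)c(OB(Br)Br)c(C(=O)CCC)c2OB(Br)Br)C1=O | intermediate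
25 | target CNP0188003.0 (pentamer A–CH2–B–CH2–C–CH2–B'–CH2–A', no stereocentre) | CCCC(=O)C1=C(O)C(C)(C)C(O)=C(Cc2c(O)c(Cc3c(O)c(Cc4c(O)c(CC5=C(O)C(C)(C)C(O)=C(C(=O)CCC)C5=O)c(O)c(C(=O)CCC)c4O)c(O)c(C(=O)CCC)c3O)c(O)c(C(=O)CCC)c2O)C1=O | target

**Step count and risks**

Total step count: 10. Longest linear sequence: 8 steps (steps 2, 4, 5, 6, 7, 8, 9, 10).

Steps most likely to fail:

Step 9. Protodeboronation of the di-ortho-methoxy arylboronate may outrun transmetalation, so that the coupling stops at the mono-coupled stage, or the benzylic bromide may be used up by hydrolysis and homocoupling. The fallback reverses the polarity (Negishi coupling); it sets out from 12, uses aryl bromide 19 as partner and comes back to the route at 23. Zinc dust (LiCl, THF, 0 °C) should insert into both benzylic C–Br bonds of 12 to give the bis(benzylzinc bromide) F1, a reagent class that tolerates ketones. Coupling of F1 with 19 (2.2 equiv) under Pd(OAc)2 and SPhos in THF at 50 °C should give 23. This path needs no arylboron compound and so also covers a failure of the borylation in step 8.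

Step 6. Alkylation may occur on enolate oxygen instead of carbon, a second alkylation may follow at the same carbon, or the benzylic bromide may be solvolysed before it is captured. The fallback replaces substitution by condensation and reduction; it sets out from 15 and comes back at 16. Oxidation of 15 with N-methylmorpholine N-oxide in MeCN (Kornblum-type) should give 3-bromo-5-butanoyl-2,4,6-trimethoxybenzaldehyde F2. Stirring F2 with 4, the Hantzsch ester and catalytic L-proline in CH2Cl2 at rt should give, by Knoevenagel condensation, the benzylidene triketone F3, which is reduced in the same flask by hydride transfer from the dihydropyridine to 16. In this reductive alkylation the new bond can form only at carbon and only once.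

Step 10. Cleavage may stay incomplete among thirteen ethers, or methylene bridges may migrate by acid-promoted retro-Friedel–Crafts exchange during long exposure to BBr3 and HBr. The fallback unmasks in two stages; it sets out from 23 and comes back at 25. Dilute HCl in THF at rt should hydrolyse only the four vinylogous methyl esters of rings A and A' to give the nonamethyl ether F4. The nine aryl methyl ethers are then cleaved with iodotrimethylsilane (Me3SiCl, NaI, MeCN, 50 °C), which should give the tridecakis(trimethylsilyl) ether F5, and methanolysis of F5 at rt releases 25.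

**Further compounds**

F1 | step 9 | 1-[3,5-bis(bromozinciomethyl)-2,4,6-trimethoxyphenyl]butan-1-one | CCCC(=O)c1c(OC)c(C[Zn]Br)c(OC)c(C[Zn]Br)c1OC
F2 | step 6 | 3-bromo-5-butanoyl-2,4,6-trimethoxybenzaldehyde | CCCC(=O)c1c(OC)c(Br)c(OC)c(C=O)c1OC
F3 | step 6 | 2-butanoyl-6-[(3-bromo-5-butanoyl-2,4,6-trimethoxyphenyl)methylidene]-3-hydroxy-4,4-dimethylcyclohex-2-ene-1,5-dione (alkene geometry not controlled, removed on reduction) | CCCC(=O)C1=C(O)C(C)(C)C(=O)C(=Cc2c(OC)c(Br)c(OC)c(C(=O)CCC)c2OC)C1=O
F4 | step 10 | nonamethyl ether of the target with rings A and A' free | CCCC(=O)C1=C(O)C(C)(C)C(O)=C(Cc2c(OC)c(Cc3c(OC)c(Cc4c(OC)c(CC5=C(O)C(C)(C)C(O)=C(C(=O)CCC)C5=O)c(OC)c(C(=O)CCC)c4OC)c(OC)c(C(=O)CCC)c3OC)c(OC)c(C(=O)CCC)c2OC)C1=O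
F5 | step 10 | tridecakis(trimethylsilyl) ether of the target | CCCC(=O)C1=C(O[Si](C)(C)C)C(C)(C)C(O[Si](C)(C)C)=C(Cc2c(O[Si](C)(C)C)c(Cc3c(O[Si](C)(C)C)c(Cc4c(O[Si](C)(C)C)c(CC5=C(O[Si](C)(C)C)C(C)(C)C(O[Si](C)(C)C)=C(C(=O)CCC)C5=O)c(O[Si](C)(C)C)c(C(=O)CCC)c4O[Si](C)(C)C)c(O[Si](C)(C)C)c(C(=O)CCC)c3O[Si](C)(C)C)c(O[Si](C)(C)C)c(C(=O)CCC)c2O[Si](C)(C)C)C1=O
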